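Early on, the south-west run reads more complex with two exchanged than isomer of the product, and the thing I would watch is how far that lead has shrunk when the flask is read.

| flask | starting complex | incoming ligand | temperature | remark | time |
|---|---|---|---|---|---|
| south-west | 0.25 M | 0.30 M | 20 °C | run made earlier |  |
| north | 0.38 M | 0.30 M | 20 °C | run made earlier |  |
| birch | 0.25 M (fed, over 8.0 d) | 0.300 M | 20 °C | all else is in the flask from the start; the feed brings no volume worth counting | 10 d |
| ash | 0.25 M (fed, over 8.0 d) | 0.300 M |  | the addition at −10 °C, then warmed to 20 °C; the feed brings no volume worth counting | 10 d |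
| maple | 0.25 M | 0.300 M | 20 °C | everything together at the start | 10 d |
| elm | 0.25 M | 0.300 M |  | everything together at the start at −10 °C, warmed to 20 °C at 8.0 d | 10 d |

south-west run (percent of the starting complex charged)

| time / d | complex with two exchanged / % | isomer of the product / % |
|---|---|---|
| 0.500 | 3.4 | 0.8 |
| 1.67 | 5.5 | 2.4 |
| 3.00 | 5.2 | 4.4 |
| 4.00 | 3.7 | 7.0 |
| 6.00 | 2.5 | 9.0 |

north run (percent of the starting complex charged)

| time / h | complex with two exchanged / % | isomer of the product / % |
|---|---|---|
| 4.00 | 0 | 0.7 |
| 8.00 | 2.0 | 0 |
| 15.0 | 1.3 | 2.9 |
| 25.0 | 3.3 | 2.4 |
| 50.0 | 2.6 | 2.5 |

(each reading ± 1 percentage point)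

- the analysis behind the earlier runs scatters by 1 percentage point, standard deviation
- steps under discussion: starting complex + incoming ligand -> leaving ligand + complex with one exchanged; complex with one exchanged + incoming ligand <-> leaving ligand + complex with two exchanged; complex with two exchanged <-> isomer of the product
- the earlier runs do not show what temperature does; that part of a forecast is a guess

- which flask leads in share of complex with two exchanged in complex with two exchanged plus isomer of the product ("all alike" within 1.5 percentage points) (birch / ash / maple / elm / all alike)
- share of complex with two exchanged in complex with two exchanged plus isomer of the product at the end, birch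
- share of complex with two exchanged in complex with two exchanged plus isomer of the product at the end, ash
- share of complex with two exchanged in complex with two exchanged plus isomer of the product at the end, maple
- share of complex with two exchanged in complex with two exchanged plus isomer of the product at the end, elm

I read the south-west table as the share of complex with two exchanged in that pair. It is 81.0 % at 0.500 d, 69.6 % at 1.67 d, 54.2 % at 3.00 d, 34.6 % at 4.00 d and 21.7 % at 6.00 d, the last resting on a reading of 2.5 % with a scatter of 1 percentage point. At one moment the isomer is fed from the complex with two exchanged, and the comparison drifts: the complex with two exchanged reads above the isomer at 1.67 d and below it at 4.00 d, while the two readings at 3.00 d lie too close to tell apart with a scatter of 1 point. This is kinetic against thermodynamic control, read on a clock.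

So the quantity I carry is the warm age, the days a flask spends at 20 °C before it is read: for ash and elm, cold until 8.0 d, it is 2.00 d. The earlier runs do not show what temperature does, so counting the cold days as nothing is my guess. That age lies beyond 1.67 d and short of 3.00 d, so I expect ash and elm between 54.2 % and 69.6 %. Maple and birch stand warm for 10 d, past the last reading, so I expect them near 21.7 %.

The forecast names ash as leader, with ash 58 %, elm 54 %, birch 17 % and maple 14 %, the last two below my figure. Its ground for the lead is “Ash is slightly ahead, since slow feeding delays formation.”

Ash gives 58.3 % and leads, with elm 56.5 %, birch 25.8 % and maple 25.1 %, so maple stands above the forecast. At its change of temperature, after 8.00 d, ash holds 0.421 % complex with two exchanged and 0.00545 % isomer, hardly any beside it. The warm age of 2.00 d then puts ash between 54.2 % and 69.6 %, and 58.3 % lies there.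

    starting complex + incoming ligand → leaving ligand + complex with one exchanged (k = 0.00293 L mol⁻¹ min⁻¹, Ea = 76.0 kJ mol⁻¹)
    complex with one exchanged + incoming ligand ⇌ leaving ligand + complex with two exchanged (K = 0.260, k = 9.12 × 10⁻⁴ L mol⁻¹ min⁻¹, Ea = 72.0 kJ mol⁻¹, ΔH = 4.00 kJ mol⁻¹)
    complex with two exchanged ⇌ isomer of the product (K = 2.88, k = 3.62 × 10⁻⁴ min⁻¹, Ea = 95.0 kJ mol⁻¹, ΔH = 9.00 kJ mol⁻¹)
    (constants at 20 °C)

The neighbour of ash with 0.15 M of starting complex keeps the same cold stretch, so its warm age is still 2.00 d and I again expect between 54.2 % and 69.6 %. It gives 62.5 %.

The numbers in the tables come from a simulation from invented constants; noise was put on by code.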